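## Analysis of the target

The target 25 is a profisetinidin-type biflavanoid in which C4 of a 5-deoxyflavan-3-ol upper unit (benzo ring A with one hydroxyl at C7, pyran ring C, catechol ring B on C2) is bonded to C6' of a (+)-catechin lower unit (phloroglucinol-type ring D, pyran ring F, catechol ring E; primes mark lower-unit atoms). Of its five stereocentres, C2 (R), C3 (R) and C4 (S) of the upper unit place ring B, the C3 hydroxyl and ring D on one face of ring C (2,3-cis-3,4-cis), while C2' (R) and C3' (S) are trans as in (+)-catechin. The seven phenolic hydroxyls, four of them in two catechols, make the free compound sensitive to base and air, and the C4–C6' bond between a doubly benzylic carbon and a very electron-rich arene can be cleaved by strong acid. The two secondary alcohols at C3 and C3' must also be told apart. Three things make the synthesis hard: the all-cis triad (capture of a flavan-4-yl cation by an arene gives 3,4-trans products), attachment at C6' instead of the more nucleophilic C8', and the missing 5-oxygen of ring A, which makes a C4 cation a poor intermediate. The strategy rests on the way ring C is assembled from its neighbours: counted along C2–C3–C4, the ring D-bearing carbon C4 is β to C2, and the two remaining ring C atoms, C4a (bonded to C4) and O1 (bonded to C2), both belong to ring A. Ring C can therefore be read as a three-carbon enone (C2 as carbonyl carbon, C3, C4 as β-carbon) closed by an ortho-hydroxyaryl nucleophile derived from ring A.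

## Retrosynthetic reasoning

**25 from 24.** No skeletal bond is cut. All seven phenols and the C3' hydroxyl are carried as benzyl ethers and C8' carries a bromine atom, so one neutral hydrogenolysis ends the route. Benzyl ethers tolerate the organometallic, basic, boron and oxidation chemistry ahead. The bromine blocks C8' so that carbon is introduced at C6'.

**24 from 23 from 22.** Only the configuration at C3 changes. The all-cis alcohol 24 comes from ketone 23 by hydride delivery to the face away from the two aryl groups, and 23 comes from the 3-epimer 22. A direct syn addition to C2=C3 that placed oxygen cis to ring D would have to approach on the face ring D shields, so the anti adduct is accepted and C3 is corrected by oxidation and reduction. This works because C3'–O is benzylated and 22 has a single free hydroxyl.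

**22 from 20.** The C3–O and C2–H bonds are cut, which leads to the enol ether C2=C3 of 4H-chromene 20. Hydroboration puts boron on C3 (β to O1, remote from the aryl-bearing C2) anti to ring D. The syn-delivered hydrogen at C2 then places ring B cis to ring D, so C2 (R) follows from C4.

**20 from 12 and 17 (key disconnection).** C4–C4a and O1–C2 are cut. Both bonds end on ring A, so one difunctional ring A reagent, boronic acid 17, delivers them. The remaining piece is enone 12, whose β-carbon already carries ring D. Three things are gained. C4 is the only new stereocentre and is set at an sp2 carbon by a chiral rhodium catalyst, not by a cation. The C4–C6' bond is never made by aromatic substitution, so the C6'/C8' problem does not arise at this stage. Ring C closes in the same operation. The forward step needs face-selective aryl transfer to a hindered β-carbon, tolerance of the aryl bromide, and cyclisation with loss of water.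

**12 from 8 and 10.** The enone C=C bond (future C3–C4) is cut by an aldol condensation between the non-enolisable aldehyde 8 and methyl ketone 10. This is convergent, and the E geometry follows from the elimination.

**8 from 5, 4, 3, 2 and 1; 10 from 9.** The formyl group at C6 comes from a C6–magnesium bond, and that from a C6–iodine bond in 5. The two halogens are installed in sequence on penta-O-benzylcatechin 3. The first halogenation goes to C8 (bromine, kept as blocker, giving 4), and the second can only go to C6 (iodine, the halogen that exchanges first). Compound 3 comes from (+)-catechin 1 through 2 by benzylation in two stages, which brings both lower stereocentres from the chiral pool. Ketone 10 is the dibenzyl ether of 9.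

**17 from 14 from 13.** The C–B bond comes from the C–Br bond of 14 by halogen–lithium exchange on the phenoxide. Bromophenol 14 comes from 13 by benzylation of the hydroxyl para to bromine.

## Alternatives that were turned down

**Alternative 1:** Ring F of the lower unit is cut at O1'–C2' and C3'–C4'. In the forward step the ortho-hydroxybenzyl alcohol A3, whose ring D already carries the complete upper unit at C6', loses water under a chiral phosphoric acid to give the ortho-quinone methide A4. This heterodiene takes up the (E)-styrenyl pinacol boronate A2 in a [4+2] cycloaddition to give the 3'-boryl flavan A1. Oxidation of C–B with retention and hydrogenolysis would finish.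
- For: the end game is short (two steps after the key step against four here), the trans relation in ring F follows from the E alkene, boron is a clean hydroxyl surrogate, and no bromine blocker is needed.
- Against: C2' and C3' are exactly the stereocentres that (+)-catechin 1 supplies ready-made; here a catalyst must create them on a crowded, chiral, fully substituted ring D.
- Against: the boron-bearing alkene carbon has to act as the nucleophilic terminus, which makes A2 a weaker 2π partner than a plain styrene.
- Against: the three ring D oxygens must be differentiated and a hydroxymethyl group introduced at C4a' to reach A3.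
- Against: the all-cis upper triad and the C4–C6' bond must be solved beforehand to reach A3, and this step does not address them.
- Comparison: alternative 1 is stronger on post-key step count. The chosen route instead makes the difficult C4 stereocentre and ring C in its key step and takes ring F from the chiral pool.

**Alternative 2:** The C3=C4 bond of a 2H-chromene is disconnected. In the forward step keto ester A6 (a diaryl ketone between C4a and C6', whose ring A oxygen carries an O-aryl mandelate benzyl ester supplying C2 and C3) undergoes intramolecular McMurry-type carbonyl coupling with TiCl3 and zinc dust. The product is the 3-benzyloxy-2H-chromene A5. Syn hydrogenation from the face opposite ring B would then set C3 and C4 together.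
- For: the all-cis triad would follow from one stereocentre without any redox correction at C3, and the C3 oxygen is in place from the start. On this point it is stronger than the chosen route.
- Against: the ketone carbon of A6 is flanked by the hexasubstituted ring D, so the coupling is crowded.
- Against: the reducing titanium species can cleave the α-aryloxy C2–O1 bond and reduce the aryl bromide.
- Against: C2 of A6 is benzylic, O-substituted and α to an ester, so it epimerises easily.
- Against: hydrogenation of the tetrasubstituted enol ether of A5, which bears a di-ortho-substituted aryl group, is among the hardest alkene reductions, and forcing conditions would also attack the benzyl ethers and the benzylic C2–O1 bond.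
- Comparison: the chosen route pays two extra steps for the C3 inversion. In return C4 is set by a catalyst on a substrate made by one aldol condensation, and C2 and C3 are set by substrate-controlled reactions of high precedent.

**Alternative 3:** The aryl ether bond O1–C8a is disconnected. In the forward step the dienone A8 carries the complete C2–C3–C4 chain with all three stereocentres, and its C4 is bonded to the quaternary carbon of a 4-methoxycyclohexa-2,5-dienone (dearomatised ring A). With acid, the C2 hydroxyl adds in conjugate fashion to C8a, and expulsion of the methoxy group restores the aromatic ring to give A7 with a free C7 hydroxyl.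
- For: the ring closes by C–O formation at an sp2 carbon, so no stereocentre is touched and C2 keeps its configuration. The 1,3-relation of O1 and O7 arises automatically, and ring A needs no selective protection. On stereochemical integrity of the ring closure it is at least as strong as the chosen route.
- Against: the key step creates no C–C bond and no stereocentre, so the C4–C4a and C4–C6' bonds and three contiguous stereocentres must be built in an open chain first.
- Against: A8 has a quaternary carbon next to a doubly benzylic carbon, so dienone–phenol 1,2-shift or fragmentation to a ring D-stabilised cation competes under acid.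
- Against: the benzylic C2 alcohol of A8 can ionise under the same acid.
- Against: the oxidative dearomatisation leading to A8 must spare the much more electron-rich rings D, B and E.
- Comparison: the chosen route forms two skeletal bonds, ring C and the C4 stereocentre in one catalytic step from two simple fragments.

Key step: step 10

## Conventions and assumption

- Bn = benzyl.
- "BrCat" = the (2R,3S)-3,5,7-tris(benzyloxy)-2-[3,4-bis(benzyloxy)phenyl]-8-bromochroman-6-yl group (the protected ring D/E/F unit).
- Assumption: the (1R,4R) enantiomer of 2,5-diphenylbicyclo[2.2.2]octa-2,5-diene is taken to deliver the aryl group to the Re face of the enone β-carbon, by analogy with the usual sense for (E)-enones. If the sense proves opposite, the (1S,4S) ligand is used.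

## Route

Step 1
Reactants: 1 (+)-catechin
Product: 2 (2R,3S)-5,7-bis(benzyloxy)-2-[3,4-bis(benzyloxy)phenyl]chroman-3-ol (5,7,3',4'-tetra-O-benzylcatechin)
Conditions: BnBr (4.4 equiv), K2CO3, DMF, 0 °C → rt
Reagents that add atoms: benzyl bromide, BrCc1ccccc1
Why: Williamson etherification; carbonate deprotonates only the four phenols, so the C3 alcohol stays free, and the mild base at low temperature limits C-benzylation and base-induced opening of the pyran ring.

Step 2
Reactants: 2 5,7,3',4'-tetra-O-benzylcatechin
Product: 3 (2R,3S)-3,5,7-tris(benzyloxy)-2-[3,4-bis(benzyloxy)phenyl]chromane (penta-O-benzylcatechin)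
Conditions: NaH, BnBr, n-Bu4NI (cat.), DMF, 0 °C → rt
Reagents that add atoms: benzyl bromide, BrCc1ccccc1
Why: Williamson etherification of the secondary alkoxide; this ether later distinguishes C3'–O of the lower unit from the one free hydroxyl that has to be oxidised, and no stereocentre is touched.

Step 3
Reactants: 3 penta-O-benzylcatechin
Product: 4 (2R,3S)-8-bromo-3,5,7-tris(benzyloxy)-2-[3,4-bis(benzyloxy)phenyl]chromane
Conditions: NBS (1.0 equiv), CH2Cl2, −78 → 0 °C
Reagents that add atoms: N-bromosuccinimide, O=C1CCC(=O)N1Br
Why: Electrophilic aromatic bromination; of the two open positions on the tri-oxygenated ring, C8 is the established site of attack for benzylated catechins, and one equivalent at low temperature should stop at the monobromide.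

Step 4
Reactants: 4 8-bromo-penta-O-benzylcatechin
Product: 5 (2R,3S)-8-bromo-6-iodo-3,5,7-tris(benzyloxy)-2-[3,4-bis(benzyloxy)phenyl]chromane
Conditions: NIS (1.2 equiv), CF3CO2H (cat.), CH2Cl2–MeCN, 0 °C → rt
Reagents that add atoms: N-iodosuccinimide, O=C1CCC(=O)N1I
Why: Electrophilic aromatic iodination at the only remaining position of the ring with three ether oxygens, which stays far more reactive than the catechol diether ring or the benzyl groups.

Step 5
Reactants: 5 8-bromo-6-iodo-penta-O-benzylcatechin
Product: 8 (2R,3S)-3,5,7-tris(benzyloxy)-2-[3,4-bis(benzyloxy)phenyl]-8-bromochromane-6-carbaldehyde, via arylmagnesium chloride 6 (not isolated), via magnesium hemiaminal alkoxide 7 (not isolated)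
Conditions: i-PrMgCl·LiCl (1.2 equiv), THF, −30 → 0 °C; DMF (3 equiv), 0 °C → rt; 1 M HCl
Reagents that add atoms: N,N-dimethylformamide, CN(C)C=O
Why: Iodine–magnesium exchange is much faster at C–I than at C–Br and is helped by the two flanking ether oxygens, so only C6 is metalated; formylation of the aryl Grignard reagent with DMF (Bouveault aldehyde synthesis) gives the aldehyde on hydrolysis.

Step 6
Reactants: 9 3',4'-dihydroxyacetophenone
Product: 10 1-[3,4-bis(benzyloxy)phenyl]ethanone
Conditions: BnBr (2.3 equiv), K2CO3, DMF, 60 °C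
Reagents that add atoms: benzyl bromide, BrCc1ccccc1
Why: Williamson etherification of both phenols; carbonate does not enolise the methyl ketone enough for C-alkylation.

Step 7
Reactants: 8 the 6-carbaldehyde; 10 1-[3,4-bis(benzyloxy)phenyl]ethanone
Product: 12 (E)-1-[3,4-bis(benzyloxy)phenyl]-3-(BrCat)prop-2-en-1-one, via aldol adduct 11 (not isolated)
Conditions: KOH, EtOH–THF, rt → 40 °C
Reagents that add atoms: none
Why: Claisen–Schmidt condensation; the enolate of 10 adds to the non-enolisable aldehyde 8 and E1cB loss of water gives the conjugated enone as its more stable E isomer, while benzyl ethers, the bromide and the catechin stereocentres are inert to hydroxide.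

Step 8
Reactants: 13 4-bromoresorcinol
Product: 14 5-(benzyloxy)-2-bromophenol
Conditions: BnBr (1.0 equiv), K2CO3 (1.0 equiv), acetone, rt → 50 °C
Reagents that add atoms: benzyl bromide, BrCc1ccccc1
Why: Williamson monoetherification; the hydroxyl para to bromine is unhindered and its phenoxide is the better nucleophile, whereas the one next to bromine is crowded and inductively deactivated, so the wanted regioisomer is expected to predominate and is separated from the dibenzyl ether by chromatography.

Step 9
Reactants: 14 5-(benzyloxy)-2-bromophenol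
Product: 17 [4-(benzyloxy)-2-hydroxyphenyl]boronic acid, via dilithiated phenoxide 15 (not isolated), via lithium triisopropoxyborate 16 (not isolated)
Conditions: n-BuLi (2.2 equiv), THF, −78 → −40 °C; B(Oi-Pr)3, −78 °C → rt; 1 M HCl
Reagents that add atoms: triisopropyl borate, CC(C)OB(OC(C)C)OC(C)C; water, O
Why: The first equivalent of n-BuLi deprotonates the phenol and the second effects bromine–lithium exchange, which at low temperature outruns lithiation of the benzyl ether; the aryllithium is trapped by the borate and acid hydrolysis releases the boronic acid.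

Step 10
Reactants: 12 the (E)-enone; 17 [4-(benzyloxy)-2-hydroxyphenyl]boronic acid
Product: 20 (4S)-7-(benzyloxy)-2-[3,4-bis(benzyloxy)phenyl]-4-(BrCat)-4H-chromene, via 1,4-adduct ketone 18 (not isolated), via cyclic hemiketal 19 (not isolated)
Conditions: [Rh(C2H4)2Cl]2 (3 mol %), (1R,4R)-2,5-diphenylbicyclo[2.2.2]octa-2,5-diene (6.6 mol %), 17 (3 equiv, in portions), KOH (0.5 equiv), dioxane–H2O 10:1, 50 °C; then pyridinium p-toluenesulfonate (cat.), toluene, 4 Å MS, rt
Reagents that add atoms: none
Why: Chloride on the monovalent rhodium–diene complex is exchanged for hydroxide, transmetalation with 17 gives an aryl–rhodium species, and this binds the enone of 12 and inserts its C=C bond so that the aryl carbon (future C4a) goes to the β-carbon carrying ring D. Hydrolysis of the resulting oxa-π-allyl rhodium enolate releases ketone 18 and returns the hydroxo complex. The closest known reaction type is the Hayashi–Miyaura reaction (rhodium–chiral diene catalysed asymmetric 1,4-addition of arylboronic acids to enones), including its use with 2-hydroxyarylboronic acids to reach 2-hydroxychromans and 4H-chromenes. Ring C closes by 6-exo-trig addition of the ortho phenol to the ketone (hemiketal 19), and the mild acid then removes water through the C2 oxocarbenium ion, which can lose a proton only from C3, so C2=C3 is the only alkene possible. The one new stereocentre, C4 (S), is set by the chiral diene, which presents the Re face of the β-carbon (ring D carbon > Cα > H) to the migrating aryl group; the catechin stereocentres are five or more bonds away and should bias the step little. The step needs 1,4- over 1,2-addition (inherent to aryl–rhodium insertion into enones) and an untouched aryl bromide (a di-ortho-substituted C–Br bond should not react with monovalent rhodium–diene complexes at 50 °C). It also needs addition to outrun protodeboronation, which is why 17 is used in excess and added in portions, and the fixed E geometry of the enone leaves the catalyst a single pair of faces to distinguish.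

Step 11
Reactants: 20 the 4H-chromene
Product: 22 (2R,3S,4S)-7-(benzyloxy)-2-[3,4-bis(benzyloxy)phenyl]-4-(BrCat)chroman-3-ol (2,3-trans-3,4-trans), via C3 alkylborane 21 (not isolated)
Conditions: BH3·THF (3 equiv), THF, 0 °C → rt; then NaOH aq, H2O2, 0 °C
Reagents that add atoms: hydrogen peroxide, OO
Why: Hydroboration–oxidation of the enol ether; boron goes to C3 (β to O1 and remote from the aryl-bearing C2) on the face opposite the bulky C4 aryl group, and the syn-delivered hydrogen at C2 places ring B cis to ring D, setting C2 (R) and C3 (S). Oxidation of C–B proceeds with retention.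

Step 12
Reactants: 22 the 2,3-trans-3,4-trans alcohol
Product: 23 (2R,4S)-7-(benzyloxy)-2-[3,4-bis(benzyloxy)phenyl]-4-(BrCat)chroman-3-one
Conditions: Dess–Martin periodinane (1.5 equiv), CH2Cl2, 0 °C → rt
Reagents that add atoms: none
Why: Dess–Martin oxidation of the only free hydroxyl under nearly neutral conditions; C2 and C4 are enolisable, but the 2,4-cis diaryl arrangement should be the more stable one, so there is no thermodynamic drive to lose it.

Step 13
Reactants: 23 the flavan-3-one
Product: 24 (2R,3R,4S)-7-(benzyloxy)-2-[3,4-bis(benzyloxy)phenyl]-4-(BrCat)chroman-3-ol (all-cis)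
Conditions: LiBH(s-Bu)3 (1.5 equiv), LiBr, THF, −78 °C; then H2O
Reagents that add atoms: none
Why: Diastereoselective ketone reduction; the bulky trialkylborohydride attacks the carbonyl from the face opposite the two cis aryl groups, so the new hydroxyl ends up cis to both (C3 R), as in the known conversion of catechin-type 3-ketones into epicatechin-type alcohols.

Step 14
Reactants: 24 the all-cis protected dimer
Product: 25 (2R,3S)-2-(3,4-dihydroxyphenyl)-6-[(2R,3R,4S)-2-(3,4-dihydroxyphenyl)-3,7-dihydroxychroman-4-yl]chromane-3,5,7-triol (target)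
Conditions: H2 (1 atm), Pd(OH)2/C, NaHCO3 (1.1 equiv), THF–MeOH–H2O, rt
Reagents that add atoms: none
Why: Catalytic hydrogenolysis removes the eight benzyl ethers and, by hydrodebromination, the C8' bromine in one operation; the buffered, non-acidic medium leaves the C4–C6' bond and all five stereocentres untouched.

## Compound list

1 | (+)-catechin | O[C@H]1Cc2c(O)cc(O)cc2O[C@@H]1c1ccc(O)c(O)c1 | starting material
2 | (2R,3S)-5,7-bis(benzyloxy)-2-[3,4-bis(benzyloxy)phenyl]chroman-3-ol | c1c(OCc3ccccc3)cc2c(c1OCc1ccccc1)C[C@H](O)[C@@H](c1ccc(OCc3ccccc3)c(OCc3ccccc3)c1)O2 | intermediate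
3 | (2R,3S)-3,5,7-tris(benzyloxy)-2-[3,4-bis(benzyloxy)phenyl]chromane | c1c(OCc3ccccc3)cc2c(c1OCc1ccccc1)C[C@H](OCc1ccccc1)[C@@H](c1ccc(OCc3ccccc3)c(OCc3ccccc3)c1)O2 | intermediate
4 | (2R,3S)-8-bromo-3,5,7-tris(benzyloxy)-2-[3,4-bis(benzyloxy)phenyl]chromane | c1c(OCc3ccccc3)c(Br)c2c(c1OCc1ccccc1)C[C@H](OCc1ccccc1)[C@@H](c1ccc(OCc3ccccc3)c(OCc3ccccc3)c1)O2 | intermediate
5 | (2R,3S)-8-bromo-6-iodo-3,5,7-tris(benzyloxy)-2-[3,4-bis(benzyloxy)phenyl]chromane | Ic1c(OCc3ccccc3)c(Br)c2c(c1OCc1ccccc1)C[C@H](OCc1ccccc1)[C@@H](c1ccc(OCc3ccccc3)c(OCc3ccccc3)c1)O2 | intermediate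
6 | 6-(chloromagnesio) derivative of 4 (aryl Grignard reagent, LiCl complex) | Cl[Mg]c1c(OCc3ccccc3)c(Br)c2c(c1OCc1ccccc1)C[C@H](OCc1ccccc1)[C@@H](c1ccc(OCc3ccccc3)c(OCc3ccccc3)c1)O2 | intermediate (not isolated)
7 | chloromagnesium alkoxide of the C6 dimethylamino carbinol (hemiaminal, carbinol centre undefined) | CN(C)C(O[Mg]Cl)c1c(OCc3ccccc3)c(Br)c2c(c1OCc1ccccc1)C[C@H](OCc1ccccc1)[C@@H](c1ccc(OCc3ccccc3)c(OCc3ccccc3)c1)O2 | intermediate (not isolated)
8 | (2R,3S)-3,5,7-tris(benzyloxy)-2-[3,4-bis(benzyloxy)phenyl]-8-bromochromane-6-carbaldehyde | O=Cc1c(OCc3ccccc3)c(Br)c2c(c1OCc1ccccc1)C[C@H](OCc1ccccc1)[C@@H](c1ccc(OCc3ccccc3)c(OCc3ccccc3)c1)O2 | intermediate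
9 | 3',4'-dihydroxyacetophenone | CC(=O)c1ccc(O)c(O)c1 | starting material
10 | 1-[3,4-bis(benzyloxy)phenyl]ethanone | CC(=O)c1ccc(OCc2ccccc2)c(OCc2ccccc2)c1 | intermediate
11 | 1-[3,4-bis(benzyloxy)phenyl]-3-hydroxy-3-(BrCat)propan-1-one (aldol adduct, carbinol centre undefined) | O=C(c1ccc(OCc2ccccc2)c(OCc2ccccc2)c1)CC(O)c1c(OCc3ccccc3)c(Br)c2c(c1OCc1ccccc1)C[C@H](OCc1ccccc1)[C@@H](c1ccc(OCc3ccccc3)c(OCc3ccccc3)c1)O2 | intermediate (not isolated)
12 | (E)-1-[3,4-bis(benzyloxy)phenyl]-3-(BrCat)prop-2-en-1-one | O=C(c1ccc(OCc2ccccc2)c(OCc2ccccc2)c1)/C=C/c1c(OCc3ccccc3)c(Br)c2c(c1OCc1ccccc1)C[C@H](OCc1ccccc1)[C@@H](c1ccc(OCc3ccccc3)c(OCc3ccccc3)c1)O2 | intermediate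
13 | 4-bromoresorcinol | Oc1ccc(Br)c(O)c1 | starting material
14 | 5-(benzyloxy)-2-bromophenol | Oc1cc(OCc2ccccc2)ccc1Br | intermediate
15 | lithium 5-(benzyloxy)-2-lithiophenoxide | [Li]Oc1cc(OCc2ccccc2)ccc1[Li] | intermediate (not isolated)
16 | dilithium [4-(benzyloxy)-2-oxidophenyl]triisopropoxyborate | [Li+].[Li+].[O-]c1cc(OCc2ccccc2)ccc1[B-](OC(C)C)(OC(C)C)OC(C)C | intermediate (not isolated)
17 | [4-(benzyloxy)-2-hydroxyphenyl]boronic acid | OB(O)c1ccc(OCc2ccccc2)cc1O | intermediate
18 | (3S)-1-[3,4-bis(benzyloxy)phenyl]-3-[4-(benzyloxy)-2-hydroxyphenyl]-3-(BrCat)propan-1-one | O=C(c1ccc(OCc2ccccc2)c(OCc2ccccc2)c1)C[C@@H](c1ccc(OCc2ccccc2)cc1O)c1c(OCc3ccccc3)c(Br)c2c(c1OCc1ccccc1)C[C@H](OCc1ccccc1)[C@@H](c1ccc(OCc3ccccc3)c(OCc3ccccc3)c1)O2 | intermediate (not isolated)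
19 | (4S)-7-(benzyloxy)-2-[3,4-bis(benzyloxy)phenyl]-4-(BrCat)chroman-2-ol (hemiketal, C2 undefined) | C(c1ccccc1)Oc1ccc2c(c1)OC(O)(c1ccc(OCc3ccccc3)c(OCc3ccccc3)c1)C[C@@H]2c1c(OCc3ccccc3)c(Br)c2c(c1OCc1ccccc1)C[C@H](OCc1ccccc1)[C@@H](c1ccc(OCc3ccccc3)c(OCc3ccccc3)c1)O2 | intermediate (not isolated)
20 | (4S)-7-(benzyloxy)-2-[3,4-bis(benzyloxy)phenyl]-4-(BrCat)-4H-chromene | C(c1ccccc1)Oc1ccc2c(c1)OC(c1ccc(OCc3ccccc3)c(OCc3ccccc3)c1)=C[C@@H]2c1c(OCc3ccccc3)c(Br)c2c(c1OCc1ccccc1)C[C@H](OCc1ccccc1)[C@@H](c1ccc(OCc3ccccc3)c(OCc3ccccc3)c1)O2 | intermediate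
21 | C3 borane of 20 (boron trans to ring B and to ring D) | C(c1ccccc1)Oc1ccc2c(c1)O[C@H](c1ccc(OCc3ccccc3)c(OCc3ccccc3)c1)[C@@H](B)[C@@H]2c1c(OCc3ccccc3)c(Br)c2c(c1OCc1ccccc1)C[C@H](OCc1ccccc1)[C@@H](c1ccc(OCc3ccccc3)c(OCc3ccccc3)c1)O2 | intermediate (not isolated)
22 | (2R,3S,4S)-7-(benzyloxy)-2-[3,4-bis(benzyloxy)phenyl]-4-(BrCat)chroman-3-ol | C(c1ccccc1)Oc1ccc2c(c1)O[C@H](c1ccc(OCc3ccccc3)c(OCc3ccccc3)c1)[C@@H](O)[C@@H]2c1c(OCc3ccccc3)c(Br)c2c(c1OCc1ccccc1)C[C@H](OCc1ccccc1)[C@@H](c1ccc(OCc3ccccc3)c(OCc3ccccc3)c1)O2 | intermediate
23 | (2R,4S)-7-(benzyloxy)-2-[3,4-bis(benzyloxy)phenyl]-4-(BrCat)chroman-3-one | C(c1ccccc1)Oc1ccc2c(c1)O[C@H](c1ccc(OCc3ccccc3)c(OCc3ccccc3)c1)C(=O)[C@@H]2c1c(OCc3ccccc3)c(Br)c2c(c1OCc1ccccc1)C[C@H](OCc1ccccc1)[C@@H](c1ccc(OCc3ccccc3)c(OCc3ccccc3)c1)O2 | intermediate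
24 | (2R,3R,4S)-7-(benzyloxy)-2-[3,4-bis(benzyloxy)phenyl]-4-(BrCat)chroman-3-ol | C(c1ccccc1)Oc1ccc2c(c1)O[C@H](c1ccc(OCc3ccccc3)c(OCc3ccccc3)c1)[C@H](O)[C@@H]2c1c(OCc3ccccc3)c(Br)c2c(c1OCc1ccccc1)C[C@H](OCc1ccccc1)[C@@H](c1ccc(OCc3ccccc3)c(OCc3ccccc3)c1)O2 | intermediate
25 | (2R,3S)-2-(3,4-dihydroxyphenyl)-6-[(2R,3R,4S)-2-(3,4-dihydroxyphenyl)-3,7-dihydroxychroman-4-yl]chromane-3,5,7-triol | Oc1ccc2c(c1)O[C@H](c1ccc(O)c(O)c1)[C@H](O)[C@@H]2c1c(O)cc2c(c1O)C[C@H](O)[C@@H](c1ccc(O)c(O)c1)O2 | target

## Step count and least certain steps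

Total: 14 steps. Longest linear sequence: 11 steps (steps 1, 2, 3, 4, 5, 7, 10, 11, 12, 13, 14 from (+)-catechin).

**Step 10, the key step.** The most likely failure is slow insertion at a β-carbon that carries a di-ortho-substituted, electron-rich aryl group, so that protodeboronation of the ortho-hydroxy boronic acid in aqueous base consumes the nucleophile first. Second is incomplete facial control. Third is acid-induced loss of ring D from C4 during the dehydration, by ipso-protonation of ring D and expulsion of a benzopyrylium ion. The fallback gives up catalyst control and sets out from iodide 5 and ketone 10. Condensation of 10 with commercial 4-benzyloxy-2-hydroxybenzaldehyde F1, promoted by dry HCl in EtOAc at 0 °C, gives the flavylium salt 7-benzyloxy-2-[3,4-dibenzyloxyphenyl]chromenylium chloride F2. The arylmagnesium reagent 6, made from 5 as in step 5, is then added in THF at −78 °C to C4 of F2, the usual site of attack of carbon nucleophiles on 2-arylbenzopyrylium salts. This comes back to the route at chromene 20, which forms together with the epimeric 4R-configured 4H-chromene F3 and has to be separated from F3 by chromatography.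

**Step 11.** Hydroboration of a trisubstituted enol ether next to the bulky C4 aryl group may be sluggish. The β-aryloxy borane could then open the pyran ring by elimination, or some reagent could approach the shielded face. The fallback sets out from 20. Dihydroxylation with catalytic OsO4 and N-methylmorpholine N-oxide in acetone–H2O, on the face anti to ring D, gives the hemiketal 7-benzyloxy-2-[3,4-dibenzyloxyphenyl]-4-BrCat-chromane-2,3-diol F4. Ionic reduction at the anomeric C2 with Et3SiH and BF3·OEt2 in CH2Cl2–MeCN at −40 °C, with axial hydride delivery to the oxocarbenium ion as in C-aryl glycoside synthesis, should leave ring B equatorial and trans to the C3 hydroxyl. This comes back at alcohol 22.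

**Step 12.** Ketone 23 can enolise toward C2 or toward the doubly benzylic C4 during oxidation or chromatography, with epimerisation or air oxidation of the enol. The fallback avoids the ketone and sets out from 22. Mitsunobu inversion with 4-nitrobenzoic acid, PPh3 and diisopropyl azodicarboxylate in toluene gives the all-cis C3 4-nitrobenzoate F5, and methanolysis of F5 with K2CO3 in MeOH–THF comes back at 24, which also bypasses step 13. The displacement at a carbinol flanked by two aryl-bearing carbons is hindered and can be diverted into elimination, which is why it is held only as a fallback.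

**Step 8.** Site selectivity between the two hydroxyls of 13 may be insufficient, and some dibenzylation will occur. The fallback fixes the oxygen pattern by substitution chemistry; it replaces starting material 13 by commercial 5-fluoro-2-nitrophenol F6. Nucleophilic aromatic substitution of the fluoride para to the nitro group with BnOH and NaH in DMF at 60 °C gives 5-benzyloxy-2-nitrophenol F7. Reduction with Fe and NH4Cl in EtOH–H2O gives 2-amino-5-benzyloxyphenol F8. Diazotisation with NaNO2 in aqueous HBr at 0 °C gives 4-benzyloxy-2-hydroxybenzenediazonium bromide F9, and Sandmeyer bromination with CuBr comes back at bromophenol 14.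

**Step 5.** The halogen–magnesium exchange may be incomplete or may partly involve C8, and the di-ortho-substituted Grignard reagent may be trapped slowly, so that protonation on work-up gives dehalogenated material. The fallback sets out from bromide 4 and skips steps 4 and 5. Vilsmeier–Haack formylation with POCl3 and DMF at 60 °C attacks the only free position of the tri-oxygenated ring to give the C6 aryl iminium chloride F10. Hydrolysis of F10 with aqueous NaOAc comes back at aldehyde 8.

## Further compounds

F1 | step 10 | 4-(benzyloxy)-2-hydroxybenzaldehyde | O=Cc1ccc(OCc2ccccc2)cc1O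
F2 | step 10 | 7-(benzyloxy)-2-[3,4-bis(benzyloxy)phenyl]chromenylium chloride | [Cl-].C(c1ccccc1)Oc1ccc2ccc(-c3ccc(OCc4ccccc4)c(OCc4ccccc4)c3)[o+]c2c1
F3 | step 10 | (4R)-7-(benzyloxy)-2-[3,4-bis(benzyloxy)phenyl]-4-(BrCat)-4H-chromene (C4 epimer of 20) | C(c1ccccc1)Oc1ccc2c(c1)OC(c1ccc(OCc3ccccc3)c(OCc3ccccc3)c1)=C[C@H]2c1c(OCc3ccccc3)c(Br)c2c(c1OCc1ccccc1)C[C@H](OCc1ccccc1)[C@@H](c1ccc(OCc3ccccc3)c(OCc3ccccc3)c1)O2
F4 | step 11 | (3S,4S)-7-(benzyloxy)-2-[3,4-bis(benzyloxy)phenyl]-4-(BrCat)chromane-2,3-diol (hemiketal, C2 undefined) | C(c1ccccc1)Oc1ccc2c(c1)OC(O)(c1ccc(OCc3ccccc3)c(OCc3ccccc3)c1)[C@@H](O)[C@@H]2c1c(OCc3ccccc3)c(Br)c2c(c1OCc1ccccc1)C[C@H](OCc1ccccc1)[C@@H](c1ccc(OCc3ccccc3)c(OCc3ccccc3)c1)O2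
F5 | step 12 | (2R,3R,4S)-7-(benzyloxy)-2-[3,4-bis(benzyloxy)phenyl]-4-(BrCat)chroman-3-yl 4-nitrobenzoate | C(c1ccccc1)Oc1ccc2c(c1)O[C@H](c1ccc(OCc3ccccc3)c(OCc3ccccc3)c1)[C@H](OC(=O)c1ccc(cc1)[N+](=O)[O-])[C@@H]2c1c(OCc3ccccc3)c(Br)c2c(c1OCc1ccccc1)C[C@H](OCc1ccccc1)[C@@H](c1ccc(OCc3ccccc3)c(OCc3ccccc3)c1)O2
F6 | step 8 | 5-fluoro-2-nitrophenol | Oc1cc(F)ccc1[N+](=O)[O-]
F7 | step 8 | 5-(benzyloxy)-2-nitrophenol | Oc1cc(OCc2ccccc2)ccc1[N+](=O)[O-]
F8 | step 8 | 2-amino-5-(benzyloxy)phenol | Nc1ccc(OCc2ccccc2)cc1O
F9 | step 8 | 4-(benzyloxy)-2-hydroxybenzenediazonium bromide | N#[N+]c1ccc(OCc2ccccc2)cc1O.[Br-]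
F10 | step 5 | N-{[(2R,3S)-3,5,7-tris(benzyloxy)-2-[3,4-bis(benzyloxy)phenyl]-8-bromochroman-6-yl]methylidene}-N-methylmethanaminium chloride | C[N+](C)=Cc1c(OCc3ccccc3)c(Br)c2c(c1OCc1ccccc1)C[C@H](OCc1ccccc1)[C@@H](c1ccc(OCc3ccccc3)c(OCc3ccccc3)c1)O2.[Cl-]
A1 | alternative 1 | octa-O-benzyl dimer with a pinacolboryl group at C3' of ring F, trans to ring E | C(c1ccccc1)Oc1ccc2c(c1)O[C@H](c1ccc(OCc3ccccc3)c(OCc3ccccc3)c1)[C@H](OCc1ccccc1)[C@@H]2c1c(OCc3ccccc3)cc2c(c1OCc1ccccc1)C[C@H](B1OC(C)(C)C(C)(C)O1)[C@@H](c1ccc(OCc3ccccc3)c(OCc3ccccc3)c1)O2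
A2 | alternative 1 | (E)-2-[3,4-bis(benzyloxy)styryl]-4,4,5,5-tetramethyl-1,3,2-dioxaborolane | CC1(C)OB(/C=C/c2ccc(OCc3ccccc3)c(OCc3ccccc3)c2)OC1(C)C
A3 | alternative 1 | protected all-cis upper unit bonded at C4 to a 2,6-bis(benzyloxy)-4-hydroxy-3-(hydroxymethyl)phenyl ring (ortho-hydroxybenzyl alcohol on ring D) | C(c1ccccc1)Oc1ccc2c(c1)O[C@H](c1ccc(OCc3ccccc3)c(OCc3ccccc3)c1)[C@H](OCc1ccccc1)[C@@H]2c1c(OCc3ccccc3)cc(O)c(CO)c1OCc1ccccc1
A4 | alternative 1 | ortho-quinone methide of ring D: 3,5-bis(benzyloxy)-6-methylidenecyclohexa-2,4-dien-1-one bonded at its C4 to C4 of the protected all-cis upper unit | C(c1ccccc1)Oc1ccc2c(c1)O[C@H](c1ccc(OCc3ccccc3)c(OCc3ccccc3)c1)[C@H](OCc1ccccc1)[C@@H]2C1=C(OCc3ccccc3)C(=C)C(=O)C=C1OCc1ccccc1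
A5 | alternative 2 | (2R)-3,7-bis(benzyloxy)-2-[3,4-bis(benzyloxy)phenyl]-4-(BrCat)-2H-chromene | C(c1ccccc1)Oc1ccc2c(c1)O[C@H](c1ccc(OCc3ccccc3)c(OCc3ccccc3)c1)C(OCc1ccccc1)=C2c1c(OCc3ccccc3)c(Br)c2c(c1OCc1ccccc1)C[C@H](OCc1ccccc1)[C@@H](c1ccc(OCc3ccccc3)c(OCc3ccccc3)c1)O2
A6 | alternative 2 | benzyl (2R)-2-[3,4-bis(benzyloxy)phenyl]-2-[5-(benzyloxy)-2-(BrCat-carbonyl)phenoxy]acetate | C(c1ccccc1)Oc1ccc(C(=O)c2c(OCc3ccccc3)c(Br)c3c(c2OCc2ccccc2)C[C@H](OCc2ccccc2)[C@@H](c2ccc(OCc4ccccc4)c(OCc4ccccc4)c2)O3)c(c1)O[C@H](c1ccc(OCc2ccccc2)c(OCc2ccccc2)c1)C(=O)OCc1ccccc1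
A7 | alternative 3 | all-cis dimer with free C7 hydroxyl, 3-O-benzyl, all other oxygens benzylated, C8' bromide | Oc1ccc2c(c1)O[C@H](c1ccc(OCc3ccccc3)c(OCc3ccccc3)c1)[C@H](OCc1ccccc1)[C@@H]2c1c(OCc3ccccc3)c(Br)c2c(c1OCc1ccccc1)C[C@H](OCc1ccccc1)[C@@H](c1ccc(OCc3ccccc3)c(OCc3ccccc3)c1)O2
A8 | alternative 3 | open-chain C2 alcohol with C4 bonded to BrCat and to C4 of a 4-methoxycyclohexa-2,5-dienone | O[C@H](c1ccc(OCc2ccccc2)c(OCc2ccccc2)c1)[C@H](OCc1ccccc1)[C@@H](C1(OC)C=CC(=O)C=C1)c1c(OCc3ccccc3)c(Br)c2c(c1OCc1ccccc1)C[C@H](OCc1ccccc1)[C@@H](c1ccc(OCc3ccccc3)c(OCc3ccccc3)c1)O2
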